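Ring A (C1 carbinol, C2–OMe, C3–Me, C4 ketone, C5–H, C6–Me) is read as a ring-expanded methyl tetronate: O–C1, C2(OMe)=C3(Me) and C4=O are the atoms of a 4-methoxy-3-methylbutenolide. Everything rests on trading its lactone bond O–C4 for the bond C4–C5. The precursor is the complete depside chain esterified with a 5,5-disubstituted tetronate that carries a (Z)-2-iodo-1-methylvinyl group on C1. Iodine–lithium exchange makes C5 a carbanion that attacks C4 across the butenolide. Collapse of the strained 7-oxanorbornadiene alkoxide closes ring A, unveils the ketone and frees the tertiary alcohol in the last operation. C1 is set earlier by enantioselective O-to-C carboxyl migration.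

Key step: step 18

Assumption: the sense of induction of TADMAP on a tetronate-derived furanyl carbonate cannot be predicted with certainty, so the (S)-catalyst is written and its antipode is to be taken if it leads to the S ester (the iodine atom allows assignment by anomalous dispersion).

Step 1
Reactants: 1 4,5-dimethylresorcinol (4,5-dimethylbenzene-1,3-diol)
Product: 2 2,4-dihydroxy-5,6-dimethylbenzaldehyde
Conditions: POCl3, DMF, 0 °C to rt; then ice-water
Reagents that add atoms: N,N-dimethylformamide CN(C)C=O; water O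
Why: Vilsmeier–Haack formylation should go, as with orcinol, to the position ortho to one hydroxyl and para to the other next to the methyl group, not to the crowded carbon between the two hydroxyls.

Step 2
Reactants: 2 2,4-dihydroxy-5,6-dimethylbenzaldehyde
Product: 3 3-chloro-2,4-dihydroxy-5,6-dimethylbenzaldehyde (ring B unit)
Conditions: SO2Cl2 (1.0 equiv), Et2O, 0 °C
Reagents that add atoms: sulfuryl chloride O=S(=O)(Cl)Cl
Why: Electrophilic aromatic chlorination can only occur at C3, the single free ring position, which is activated by both hydroxyl groups.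

Step 3
Reactants: 2 2,4-dihydroxy-5,6-dimethylbenzaldehyde
Product: 4 4-(benzyloxy)-2-hydroxy-5,6-dimethylbenzaldehyde
Conditions: BnBr (1.0 equiv), K2CO3, acetone, reflux
Reagents that add atoms: benzyl bromide BrCc1ccccc1
Why: In this Williamson etherification the 2-OH is held in a hydrogen bond to the formyl group, so the free 4-OH is alkylated.

Step 4
Reactants: 4 4-(benzyloxy)-2-hydroxy-5,6-dimethylbenzaldehyde
Product: 5 4-(benzyloxy)-2-methoxy-5,6-dimethylbenzaldehyde
Conditions: MeI, K2CO3, DMF, 40 °C
Reagents that add atoms: iodomethane CI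
Why: Williamson etherification in a dipolar solvent caps the remaining chelated phenol.

Step 5
Reactants: 5 4-(benzyloxy)-2-methoxy-5,6-dimethylbenzaldehyde
Product: 6 4-hydroxy-2-methoxy-5,6-dimethylbenzaldehyde (ring D unit, acid masked as aldehyde)
Conditions: H2 (1 atm), Pd/C, EtOAc, rt
Reagents that add atoms: none
Why: Hydrogenolysis of the benzyl aryl ether is faster than reduction of the hindered, electron-rich aldehyde.

Step 6
Reactants: 7 propargyl alcohol
Product: 9 (Z)-3-iodo-2-methylprop-2-en-1-ol, via alkenylmagnesium alkoxide 8 (not isolated)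
Conditions: MeMgBr (2.5 equiv), CuI (cat.), THF, −10 °C to rt; then I2, −10 °C; dilute HCl
Reagents that add atoms: methylmagnesium bromide C[Mg]Br; iodine II
Why: Copper-catalysed anti-carbomagnesiation of the propargylic alkoxide puts methyl on the inner carbon and magnesium on the terminal carbon inside a five-membered chelate, so iodinolysis with retention leaves iodine cis to CH2OH.

Step 7
Reactants: 9 (Z)-3-iodo-2-methylprop-2-en-1-ol
Product: 10 (Z)-3-iodo-2-methylprop-2-enal
Conditions: MnO2, CH2Cl2, rt, dark; used at once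
Reagents that add atoms: none
Why: Allylic alcohol oxidation on MnO2 is neutral, and immediate use of the product in the dark should keep the Z geometry.

Step 8
Reactants: 10 (Z)-3-iodo-2-methylprop-2-enal; 11 methyl (E)-3-methoxy-2-methylacrylate
Product: 13 (±)-5-[(Z)-1-iodoprop-1-en-2-yl]-4-methoxy-3-methylfuran-2(5H)-one, via lithiated acrylate 12 (not isolated)
Conditions: 11, LiN(iPr)2, THF, −95 °C; then 10, −95 °C to rt; AcOH
Reagents that add atoms: none
Why: In this vinyl-carbanion tetronate synthesis the β-lithio-β-methoxyacrylate, held cis to the ester by chelation, adds 1,2 to the enal and the cis alkoxide lactonises; C1 forms racemic and is planarised in the next step.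

Step 9
Reactants: 13 (±)-tetronate; 14 phenyl chloroformate
Product: 16 5-[(Z)-1-iodoprop-1-en-2-yl]-4-methoxy-3-methylfuran-2-yl phenyl carbonate, via potassium furanolate 15 (not isolated)
Conditions: KN(SiMe3)2, THF, −78 °C; then 14, −78 °C to 0 °C
Reagents that add atoms: none
Why: O-acylation of a potassium dienolate by a hard chloroformate is favoured, and it gains the aromaticity of the furan.

Step 10
Reactants: 16 furanyl phenyl carbonate
Product: 17 phenyl (2R)-2-[(Z)-1-iodoprop-1-en-2-yl]-3-methoxy-4-methyl-5-oxo-2,5-dihydrofuran-2-carboxylate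
Conditions: (S)-TADMAP [3-(1-acetoxy-2,2,2-triphenylethyl)-4-(dimethylamino)pyridine] (10 mol %), toluene, 0 °C
Reagents that add atoms: none
Why: In this Steglich-type O-to-C carboxyl migration under chiral nucleophilic catalysis the acylpyridinium/furanolate ion pair recombines at C5 of the furan, the site where tetronate dienolates react, and the catalyst selects the face, which sets C1 as R.

Step 11
Reactants: 17 (R)-phenyl ester
Product: 18 (2R)-2-[(Z)-1-iodoprop-1-en-2-yl]-3-methoxy-4-methyl-5-oxo-2,5-dihydrofuran-2-carboxylic acid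
Conditions: LiOH, THF/H2O, 0 °C, short; cold 1 M HCl; used at once
Reagents that add atoms: lithium hydroxide [Li+].[OH-]
Why: Saponification takes the activated phenyl ester much faster than the vinylogous carbonate of the tetronate, and cold acidic work-up limits the time spent as carboxylate.

Step 12
Reactants: 18 (R)-tetronate acid; 3 3-chloro-2,4-dihydroxy-5,6-dimethylbenzaldehyde
Product: 20 2-chloro-4-formyl-3-hydroxy-5,6-dimethylphenyl ester of 18 (tetronate–ring B aldehyde), via acid chloride 19 (not isolated)
Conditions: (COCl)2, DMF (cat.), CH2Cl2, 0 °C; then 3, Et3N, DMAP (cat.), CH2Cl2, 0 °C to rt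
Reagents that add atoms: none
Why: In this acid chloride esterification with nucleophilic catalysis the acid has no α-hydrogen, and the non-chelated, more acidic 4-OH of 3 reacts while the 2-OH stays bonded to the formyl group.

Step 13
Reactants: 20 tetronate–ring B aldehyde
Product: 21 tetronate–ring B acid
Conditions: NaClO2, NaH2PO4, 2-methyl-2-butene, t-BuOH/THF/H2O, 0 °C to rt
Reagents that add atoms: sodium chlorite [Na+].[O-]Cl=O
Why: Pinnick oxidation touches only the aldehyde at about pH 4, and the alkene scavenger keeps hypochlorous acid from the phenol and the alkenyl iodide.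

Step 14
Reactants: 21 tetronate–ring B acid; 22 2,4-dihydroxy-3,6-dimethylbenzaldehyde (ring C unit)
Product: 24 tetronate–B–C aldehyde, via mixed trifluoroacetic anhydride 23 (not isolated)
Conditions: (CF3CO)2O, toluene, rt
Reagents that add atoms: none
Why: Mixed-anhydride depside esterification works for 2-hydroxy-6-methylbenzoic acids and acylates only the free 4-OH of 22, because both chelated 2-OH groups are inert.

Step 15
Reactants: 24 tetronate–B–C aldehyde
Product: 25 tetronate–B–C acid
Conditions: NaClO2, NaH2PO4, 2-methyl-2-butene, t-BuOH/THF/H2O, 0 °C to rt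
Reagents that add atoms: sodium chlorite [Na+].[O-]Cl=O
Why: Pinnick oxidation proceeds as in step 13, and the aryl esters are stable in the weakly acidic buffer.

Step 16
Reactants: 25 tetronate–B–C acid; 6 4-hydroxy-2-methoxy-5,6-dimethylbenzaldehyde
Product: 27 tetronate–B–C–D aldehyde, via mixed trifluoroacetic anhydride 26 (not isolated)
Conditions: (CF3CO)2O, toluene, rt
Reagents that add atoms: none
Why: This is the same mixed-anhydride depside esterification, and 6 offers a single hydroxyl group.

Step 17
Reactants: 27 tetronate–B–C–D aldehyde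
Product: 28 tetronate–B–C–D acid
Conditions: NaClO2, NaH2PO4, 2-methyl-2-butene, t-BuOH/THF/H2O, 0 °C to rt
Reagents that add atoms: sodium chlorite [Na+].[O-]Cl=O
Why: Pinnick oxidation unmasks the ring D acid before the organolithium step, which an aldehyde would not survive.

Step 18
Reactants: 28 tetronate–B–C–D acid
Product: 33 CNP0248758.1 (target), via trilithium salt 29 (not isolated), via alkenyllithium 30 (not isolated), via bridged alkoxide 31 (not isolated), via tetralithium quinolate 32 (not isolated)
Conditions: MeLi (3.0 equiv), THF, −78 °C; t-BuLi (2.1 equiv), THF/Et2O/pentane, −100 °C to −40 °C; AcOH, −78 °C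
Reagents that add atoms: none
Why: Proposed new method: MeLi first turns the acid and both phenols into lithium salts (29), which also deactivates the three benzoate carbonyls; t-BuLi then exchanges the alkenyl iodide with retention (30), and the C5 carbanion, held cis to C1, adds to the lactone carbonyl C4 from the butenolide face that bears the alkenyl group to give the 7-oxanorbornadiene alkoxide 31, whose strain is released by cleavage of the O–C4 bridge to the C4 ketone and the C1 alkoxide (32). The closest known reaction types are the Parham cyclisation, the anionic 1,4 O-to-C acyl shift and the Dieckmann stage of the Hauser–Kraus annulation, above all its aryne variant, where an sp2 carbanion two atoms from the carbinol carbon of a phthalide closes on the lactone carbonyl through the same oxa-bridged intermediate and not on the geminal nitrile. The carbocycle closes in the 6-exo-trig mode (5-exo-trig for the transient O-bridged ring). No new stereocentre remains: C1 is untouched and keeps R, while C4 of 31 is fixed by the bicycle and becomes planar again. The step needs attack at C4 in preference to the geminal aryl ester (a 4-exo closure on a carbonyl shielded by quaternary C1 and a 2,6-disubstituted aryl group made a poorer leaving group by its phenoxide) and to the di-ortho-substituted benzoates, and exchange at −100 °C should outrun addition of t-BuLi to any ester. Because the lactone is both protecting group of the alcohol and acyl donor, the quinol ester, whose free acid would lose CO2 and aromatise, appears only in the last operation.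

Compound list
1 | 4,5-dimethylresorcinol | Cc1cc(O)cc(O)c1C | starting material
2 | 2,4-dihydroxy-5,6-dimethylbenzaldehyde | O=Cc1c(O)cc(O)c(C)c1C | intermediate
3 | 3-chloro-2,4-dihydroxy-5,6-dimethylbenzaldehyde | O=Cc1c(O)c(Cl)c(O)c(C)c1C | intermediate
4 | 4-(benzyloxy)-2-hydroxy-5,6-dimethylbenzaldehyde | O=Cc1c(O)cc(OCc2ccccc2)c(C)c1C | intermediate
5 | 4-(benzyloxy)-2-methoxy-5,6-dimethylbenzaldehyde | O=Cc1c(OC)cc(OCc2ccccc2)c(C)c1C | intermediate
6 | 4-hydroxy-2-methoxy-5,6-dimethylbenzaldehyde | O=Cc1c(OC)cc(O)c(C)c1C | intermediate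
7 | propargyl alcohol | C#CCO | starting material
8 | bromomagnesium (Z)-3-(bromomagnesio)-2-methylprop-2-en-1-olate | Br[Mg]OC/C(C)=C\[Mg]Br | intermediate
9 | (Z)-3-iodo-2-methylprop-2-en-1-ol | OC/C(C)=C\I | intermediate
10 | (Z)-3-iodo-2-methylprop-2-enal | O=C/C(C)=C\I | intermediate
11 | methyl (E)-3-methoxy-2-methylacrylate | CO/C=C(\C)C(=O)OC | starting material
12 | methyl 3-lithio-3-methoxy-2-methylacrylate (Li cis to the ester) | CO/C([Li])=C(\C)C(=O)OC | intermediate
13 | (±)-5-[(Z)-1-iodoprop-1-en-2-yl]-4-methoxy-3-methylfuran-2(5H)-one | COC1=C(C)C(=O)OC1/C(C)=C\I | intermediate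
14 | phenyl chloroformate | O=C(Cl)Oc1ccccc1 | starting material
15 | potassium 5-[(Z)-1-iodoprop-1-en-2-yl]-4-methoxy-3-methylfuran-2-olate | COc1c(C)c([O-])oc1/C(C)=C\I.[K+] | intermediate
16 | 5-[(Z)-1-iodoprop-1-en-2-yl]-4-methoxy-3-methylfuran-2-yl phenyl carbonate | COc1c(C)c(OC(=O)Oc2ccccc2)oc1/C(C)=C\I | intermediate
17 | phenyl (2R)-2-[(Z)-1-iodoprop-1-en-2-yl]-3-methoxy-4-methyl-5-oxo-2,5-dihydrofuran-2-carboxylate | COC1=C(C)C(=O)O[C@@]1(/C(C)=C\I)C(=O)Oc1ccccc1 | intermediate
18 | (2R)-2-[(Z)-1-iodoprop-1-en-2-yl]-3-methoxy-4-methyl-5-oxo-2,5-dihydrofuran-2-carboxylic acid | COC1=C(C)C(=O)O[C@@]1(/C(C)=C\I)C(=O)O | intermediate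
19 | acid chloride of 18 | COC1=C(C)C(=O)O[C@@]1(/C(C)=C\I)C(=O)Cl | intermediate
20 | tetronate–ring B aldehyde | COC1=C(C)C(=O)O[C@@]1(/C(C)=C\I)C(=O)Oc1c(C)c(C)c(C=O)c(O)c1Cl | intermediate
21 | tetronate–ring B acid | COC1=C(C)C(=O)O[C@@]1(/C(C)=C\I)C(=O)Oc1c(C)c(C)c(C(=O)O)c(O)c1Cl | intermediate
22 | 2,4-dihydroxy-3,6-dimethylbenzaldehyde | O=Cc1c(O)c(C)c(O)cc1C | starting material
23 | mixed trifluoroacetic anhydride of 21 | COC1=C(C)C(=O)O[C@@]1(/C(C)=C\I)C(=O)Oc1c(C)c(C)c(C(=O)OC(=O)C(F)(F)F)c(O)c1Cl | intermediate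
24 | tetronate–B–C aldehyde | COC1=C(C)C(=O)O[C@@]1(/C(C)=C\I)C(=O)Oc1c(C)c(C)c(C(=O)Oc2cc(C)c(C=O)c(O)c2C)c(O)c1Cl | intermediate
25 | tetronate–B–C acid | COC1=C(C)C(=O)O[C@@]1(/C(C)=C\I)C(=O)Oc1c(C)c(C)c(C(=O)Oc2cc(C)c(C(=O)O)c(O)c2C)c(O)c1Cl | intermediate
26 | mixed trifluoroacetic anhydride of 25 | COC1=C(C)C(=O)O[C@@]1(/C(C)=C\I)C(=O)Oc1c(C)c(C)c(C(=O)Oc2cc(C)c(C(=O)OC(=O)C(F)(F)F)c(O)c2C)c(O)c1Cl | intermediate
27 | tetronate–B–C–D aldehyde | COC1=C(C)C(=O)O[C@@]1(/C(C)=C\I)C(=O)Oc1c(C)c(C)c(C(=O)Oc2cc(C)c(C(=O)Oc3cc(OC)c(C=O)c(C)c3C)c(O)c2C)c(O)c1Cl | intermediate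
28 | tetronate–B–C–D acid | COC1=C(C)C(=O)O[C@@]1(/C(C)=C\I)C(=O)Oc1c(C)c(C)c(C(=O)Oc2cc(C)c(C(=O)Oc3cc(OC)c(C(=O)O)c(C)c3C)c(O)c2C)c(O)c1Cl | intermediate
29 | trilithium salt of 28 (carboxylate and two phenoxides) | COC1=C(C)C(=O)O[C@@]1(/C(C)=C\I)C(=O)Oc1c(C)c(C)c(C(=O)Oc2cc(C)c(C(=O)Oc3cc(OC)c(C(=O)[O-])c(C)c3C)c([O-])c2C)c([O-])c1Cl.[Li+].[Li+].[Li+] | intermediate
30 | (Z)-alkenyllithium from 29 | COC1=C(C)C(=O)O[C@@]1(/C(C)=C\[Li])C(=O)Oc1c(C)c(C)c(C(=O)Oc2cc(C)c(C(=O)Oc3cc(OC)c(C(=O)[O-])c(C)c3C)c([O-])c2C)c([O-])c1Cl.[Li+].[Li+].[Li+] | intermediate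
31 | 7-oxabicyclo[2.2.1]hepta-2,5-dien-1-olate (O bridge C1–C4, alkoxide on C4) | COC1=C(C)[C@]2([O-])C=C(C)[C@]1(O2)C(=O)Oc1c(C)c(C)c(C(=O)Oc2cc(C)c(C(=O)Oc3cc(OC)c(C(=O)[O-])c(C)c3C)c([O-])c2C)c([O-])c1Cl.[Li+].[Li+].[Li+].[Li+] | intermediate
32 | tetralithium salt of the target | COC1=C(C)C(=O)C=C(C)[C@]1([O-])C(=O)Oc1c(C)c(C)c(C(=O)Oc2cc(C)c(C(=O)Oc3cc(OC)c(C(=O)[O-])c(C)c3C)c([O-])c2C)c([O-])c1Cl.[Li+].[Li+].[Li+].[Li+] | intermediate
33 | CNP0248758.1, (R) at C1 of ring A | COC1=C(C)C(=O)C=C(C)[C@]1(O)C(=O)Oc1c(C)c(C)c(C(=O)Oc2cc(C)c(C(=O)Oc3cc(OC)c(C(=O)O)c(C)c3C)c(O)c2C)c(O)c1Cl | target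

Total step count: 18. Longest linear sequence: 13 steps (steps 6 to 18, from propargyl alcohol 7).

Steps most likely to fail

1. Step 18 (key step). The alkenyllithium may close on the geminal aryl ester. It may also be quenched by proton transfer from a benzylic methyl group, or the polyanion may not stay in solution at low temperature. The fallback sets out from 28 and comes back at 33. Miyaura borylation (PdCl2(dppf), B2pin2, excess KOAc, dioxane, 60 °C) should replace iodine with retention and give the pinacol (Z)-alkenylboronate F1. Treatment with [Rh(OH)(cod)]2 in dioxane at 60 °C then transmetalates boron to monovalent rhodium. The alkenylrhodium acylates itself with the lactone by 1,2-addition and loss of the alkoxide. This is the known ketone synthesis by intramolecular acylation of an organorhodium with an ester, run under neutral conditions that leave the aryl esters and free phenols alone.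

2. Step 10. Facial selectivity may be poor, part of the carboxyl group may migrate to C3, or the C5=C6 geometry may erode in the furanolate. The fallback sets out from 16 and comes back at 17, and it replaces asymmetric catalysis by resolution. Achiral 4-(dimethylamino)pyridine in CH2Cl2 should give the racemic phenyl ester F2. Preparative chromatography on a chiral stationary phase then separates 17 from its (S)-enantiomer F3.

3. Step 11. The carboxylate, a vinylogous malonate half ester, may lose CO2 to the furanolate during basic hydrolysis. The fallback sets out from 13 and comes back at 18, and it never passes through basic medium. Compound 13 is deprotonated as in step 9 and 15 is trapped with 2,2,2-trichloroethyl chloroformate to give the furanyl trichloroethyl carbonate F4. The same catalyst should move the carboxyl group to C1 and give the (R)-trichloroethyl ester F5. An alkoxide is a poorer leaving group than the furanolate, so no scrambling is expected. Reductive cleavage with Zn in AcOH/THF at 0 °C releases 18 in its protonated form.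

Further compounds
F1 | step 18 | pinacol (Z)-alkenylboronate of 28 | COC1=C(C)C(=O)O[C@@]1(/C(C)=C\B2OC(C)(C)C(C)(C)O2)C(=O)Oc1c(C)c(C)c(C(=O)Oc2cc(C)c(C(=O)Oc3cc(OC)c(C(=O)O)c(C)c3C)c(O)c2C)c(O)c1Cl
F2 | step 10 | racemic phenyl 2-[(Z)-1-iodoprop-1-en-2-yl]-3-methoxy-4-methyl-5-oxo-2,5-dihydrofuran-2-carboxylate | COC1=C(C)C(=O)OC1(/C(C)=C\I)C(=O)Oc1ccccc1
F3 | step 10 | (S)-enantiomer of 17 | COC1=C(C)C(=O)O[C@]1(/C(C)=C\I)C(=O)Oc1ccccc1
F4 | step 11 | 5-[(Z)-1-iodoprop-1-en-2-yl]-4-methoxy-3-methylfuran-2-yl 2,2,2-trichloroethyl carbonate | COc1c(C)c(OC(=O)OCC(Cl)(Cl)Cl)oc1/C(C)=C\I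
F5 | step 11 | 2,2,2-trichloroethyl (2R)-2-[(Z)-1-iodoprop-1-en-2-yl]-3-methoxy-4-methyl-5-oxo-2,5-dihydrofuran-2-carboxylate | COC1=C(C)C(=O)O[C@@]1(/C(C)=C\I)C(=O)OCC(Cl)(Cl)Cl
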